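Remark on the chemistry: the ester alkene is read from the SMILES as Z (methyl cis to the ester carbonyl, trans to CH2OH). Compound numbers refer to the list after the steps.

## Analysis of the target

Target 22 is an acyclic ester whose only rings are two benzene rings. The text uses these labels (not the IUPAC locants of the names): C1 is the carbinol carbon bearing the 4-methoxyphenyl ring, C2 the adjacent methine, C3 the acylated CH2O on C2, C4 the allylic CH2 on C2, and C5=C6 the (E)-alkene ending in the 3,4-dimethoxyphenyl ring. C1 and C2 are the only stereocentres, both (S); with the chain aryl–C1–C2–C3 drawn zigzag, the C1 oxygen and the C4 arm lie on opposite sides (1,2-anti). The acyl part is a (Z)-2-(hydroxymethyl)but-2-enoate, the less stable geometry of a 2-substituted but-2-enoate. The 4-methoxybenzylic C1–OH ionises easily with acid, the Z-enoate can isomerise by reversible conjugate addition, the C3 ester can migrate to O1 under base, and C4 is doubly allylic. The synthesis is hard because the anti C1/C2 pair must be set in an open chain, three hydroxyl groups must be told apart so that only C3–O is acylated, and the Z geometry must survive ester formation. The strategy rests on C2 carrying one hydrogen and the C3H2–O group next to the C1 stereocentre: C2–H and C3–O are the two bonds a hydroboration–oxidation adds across a C2=C3 methylidene, and a bulky borane leaves the internal C5=C6 alkene alone.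

## Retrosynthetic reasoning

22 from 21. The last operation only removes two silyl ethers, one on O1 and one on the CH2OH of the acyl group. Silyl groups are chosen because fluoride removes them without the acid that would ionise C1–O and without the base that would move the ester.

21 from 13 and 19. The ester C–O bond at C3 is cut. This is the most convergent cut, and it puts the Z-alkene into a small fragment that can be made separately. The forward reaction must acylate the one free hydroxyl of 13 quickly enough that the Z-enoate does not isomerise; the mixed anhydride 20 serves this.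

19 from 14. The carboxyl carbon–alkenyl bond is cut, so the Z geometry becomes that of alkenyl iodide 17. Carboxylation of alkenyllithium 18 proceeds with retention. Iodide 17 comes from alcohol 16 and iodo-enal 15, and 15 from α-iodination of enal 14, whose elimination step gives the needed geometry.

13 from 11. The C2–H and C3–O bonds are cut back to the C2=C3 methylidene. This is the only disconnection that creates the C2 stereocentre from the C1 stereocentre already present and at the same time delivers C3–OH free while O1 is masked. The forward step must choose one alkene face (anti induction) and one of two alkenes; borane 12 is the intermediate.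

11 from 9. The silyl ether is traced to alcohol 10, and the C1 stereocentre to a Sharpless kinetic resolution of racemate 9. A Corey–Bakshi–Shibata reduction of 8 would be one step shorter. Its two carbonyl substituents, an aryl ring and a 1-substituted vinyl group, are flat groups of similar size, so the sense and degree of discrimination cannot be predicted. The resolution costs at most half of 9 but its outcome follows from a well-tested mnemonic.

9 from 7. C1–H is removed to give enone 8, and the C2=C3 bond is cut back to ketone 7 and a one-carbon electrophile. Ketone 7 has a single α-CH2, so only one methylidene can form.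

7 from 5 and 4. The C2–C4 bond is cut: enolate 6 of ketone 5 is alkylated by allylic bromide 4, which brings in the complete C4–C6 arm with its E-alkene.

4 from 1. The bromide is traced through alcohol 3 to acid 1, reduced by way of mixed anhydride 2 so that the conjugated alkene is not touched.

## Alternatives that were turned down

Alternative 1: The C2–C4 bond is cut by a [3,3] transform. The lithium alkoxide–enolate dianion of (R)-1-(3,4-dimethoxyphenyl)prop-2-en-1-yl (S)-3-hydroxy-3-(4-methoxyphenyl)propanoate A1 would undergo an Ireland–Claisen rearrangement through a chair to (2R,3S)-2-[(E)-3-(3,4-dimethoxyphenyl)prop-2-en-1-yl]-3-hydroxy-3-(4-methoxyphenyl)propanoic acid A2.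
- For it: C2–C4, the C2 stereocentre and the E C5=C6 alkene form in one concerted step, and no question of alkene site selectivity arises. On these points it is stronger than the chosen route.
- Against it: A1 is an ester of a 1-arylallyl alcohol with an electron-rich ring. Such esters ionise and transpose to the achiral cinnamyl isomer, which erases the chirality to be relayed.
- Two separate enantioselective preparations are needed, and one stereocentre is consumed only as a relay.
- The sense of transfer depends on the enolate geometry of a dianion that can also lose its β-alkoxide or fragment by retro-aldol while it warms to rearrange.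
- A2 is an acid; it must still be reduced at C3 and its two hydroxyls distinguished.
- Comparison: the chosen strategy needs one external source of chirality, uses robust intermediates and gives the hydroxyls already differentiated.

Alternative 2: The C1–aryl bond is cut. An aryl Grignard reagent would add under magnesium-halide chelation to (S,E)-5-(3,4-dimethoxyphenyl)-2-[(methoxymethoxy)methyl]pent-4-enal A3 to give (1S,2S,E)-5-(3,4-dimethoxyphenyl)-2-[(methoxymethoxy)methyl]-1-(4-methoxyphenyl)pent-4-en-1-ol A4.
- For it: the aryl group enters last, and a six-membered chelate with attack opposite the C4 arm predicts the anti pair.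
- The C2 centre would come from an enzymatic desymmetrisation that loses no material. This is stronger than the resolution used here.
- Against it: A3 has an epimerisable α-stereocentre and a β-alkoxy group that can eliminate.
- Chelation through an acetal oxygen competes poorly with the fast non-chelated addition of an aryl Grignard reagent.
- In A4 the acetal sits on O3, the oxygen that must be acylated. Its removal needs acid next to the ionisable C1 carbinol, so a protecting-group exchange is added to an already longer sequence.
- Comparison: the chosen strategy offers a free C3–OH directly and avoids any acidic deprotection.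

Alternative 3: The ester is cut at the acyl carbon on both sides. (1S,2S)-2-[(E)-3-(3,4-dimethoxyphenyl)prop-2-en-1-yl]-1-(4-methoxyphenyl)propane-1,3-diol A5, iodide 17 and a one-carbon carbonyl source would combine on palladium to (2S,3S)-2-[(E)-3-(3,4-dimethoxyphenyl)prop-2-en-1-yl]-3-hydroxy-3-(4-methoxyphenyl)propyl (Z)-2-[(tert-butyldimethylsilyloxy)methyl]but-2-enoate A6.
- For it: the alkene geometry is locked in 17 and no activated acyl derivative that could isomerise is formed.
- The carboxylation step and the O1 protecting group are saved. On Z integrity and on step count for the acyl part it is stronger.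
- Against it: it presupposes A5 and so leaves the C1/C2 problem unanswered.
- The alcohol would be the limiting nucleophile in a reaction normally run with excess alcohol.
- The styrenyl alkene can insert into the alkenylpalladium species.
- Primary-over-secondary selectivity is not enforced.
- Comparison: the chosen strategy supplies the stereochemistry and an unambiguous acylation site, and keeps this carbonylation in reserve for the ester bond.

Key step: step 8

## Route

Step 1
Reactants: 1 (E)-3-(3,4-dimethoxyphenyl)prop-2-enoic acid
Product: 3 (E)-3-(3,4-dimethoxyphenyl)prop-2-en-1-ol, via mixed carbonic anhydride 2 (not isolated)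
Conditions: ClCO2Et, Et3N, THF, −10 °C; then NaBH4, THF/H2O, 0 °C → rt
Reagents that add atoms: none
Why: Mixed-anhydride reduction of a carboxylic acid: borohydride attacks the more electrophilic acyl carbonyl of 2 and reduces the resulting aldehyde 1,2; the conjugated alkene, which LiAlH4 would endanger, is left alone.

Step 2
Reactants: 3 (E)-3-(3,4-dimethoxyphenyl)prop-2-en-1-ol
Product: 4 (E)-4-(3-bromoprop-1-en-1-yl)-1,2-dimethoxybenzene
Conditions: PBr3 (0.4 equiv), Et2O, 0 °C; used at once
Reagents that add atoms: phosphorus tribromide, BrP(Br)Br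
Why: Bromination of a primary allylic alcohol through its phosphite ester; ether and low temperature limit ionisation of the electron-rich cinnamyl bromide, which is not stored.

Step 3
Reactants: 5 1-(4-methoxyphenyl)ethan-1-one; 4 (E)-4-(3-bromoprop-1-en-1-yl)-1,2-dimethoxybenzene
Product: 7 (E)-5-(3,4-dimethoxyphenyl)-1-(4-methoxyphenyl)pent-4-en-1-one, via lithium enolate 6 (not isolated)
Conditions: LiN(iPr)2 (1.5 equiv), 5 (1.5 equiv), THF, −78 °C; then 4 (1.0 equiv), −78 → 0 °C
Reagents that add atoms: none
Why: Lithium enolate alkylation by SN2 attack at the primary allylic carbon forms the C2–C4 bond; 5 has one enolisable position, and an excess of enolate over bromide limits dialkylation.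

Step 4
Reactants: 7 (E)-5-(3,4-dimethoxyphenyl)-1-(4-methoxyphenyl)pent-4-en-1-one
Product: 8 (E)-5-(3,4-dimethoxyphenyl)-1-(4-methoxyphenyl)-2-methylidenepent-4-en-1-one
Conditions: (CH2O)n, iPr2NH2+ CF3CO2−, CF3CO2H (cat.), THF, reflux; used directly
Reagents that add atoms: paraformaldehyde (formaldehyde source), C=O
Why: Mannich-type α-methylenation: the enol of 7 adds to the iminium ion formed from formaldehyde and the β-amino ketone loses amine; the single α-CH2 allows only one methylidene, and the mild ammonium salt does not move the C5=C6 alkene.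

Step 5
Reactants: 8 (E)-5-(3,4-dimethoxyphenyl)-1-(4-methoxyphenyl)-2-methylidenepent-4-en-1-one
Product: 9 rac-(E)-5-(3,4-dimethoxyphenyl)-1-(4-methoxyphenyl)-2-methylidenepent-4-en-1-ol
Conditions: NaBH4, CeCl3·7H2O, MeOH, −40 → 0 °C
Reagents that add atoms: none
Why: Luche reduction: the cerium-activated carbonyl takes hydride 1,2, which avoids the conjugate reduction to which aryl vinyl ketones are prone; the racemate is intended.

Step 6
Reactants: 9 rac-(E)-5-(3,4-dimethoxyphenyl)-1-(4-methoxyphenyl)-2-methylidenepent-4-en-1-ol
Product: 10 (S,E)-5-(3,4-dimethoxyphenyl)-1-(4-methoxyphenyl)-2-methylidenepent-4-en-1-ol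
Conditions: Ti(OiPr)4 (0.15 equiv), L-(+)-diisopropyl tartrate (0.2 equiv), tBuOOH (0.6 equiv), 4 Å molecular sieves, CH2Cl2, −20 °C
Reagents that add atoms: none
Why: Sharpless kinetic resolution: with L-(+)-tartrate the titanium peroxide complex epoxidises the (R)-alcohol, whose carbinol hydrogen faces the delivered oxygen, much faster than the (S)-alcohol, which is recovered; the C5=C6 alkene has no coordinating hydroxyl and should not react.

Step 7
Reactants: 10 (S,E)-5-(3,4-dimethoxyphenyl)-1-(4-methoxyphenyl)-2-methylidenepent-4-en-1-ol
Product: 11 tert-butyl{[(S,E)-5-(3,4-dimethoxyphenyl)-1-(4-methoxyphenyl)-2-methylidenepent-4-en-1-yl]oxy}dimethylsilane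
Conditions: tBuMe2SiCl, imidazole, DMF, rt
Reagents that add atoms: tert-butyldimethylsilyl chloride, CC(C)(C)[Si](C)(C)Cl
Why: Imidazole-mediated silylation of a secondary alcohol; the chloride is preferred to the silyl triflate so that the benzylic, allylic C1–O bond is not ionised, and no stereocentre is touched.

Step 8
Reactants: 11 tert-butyl{[(S,E)-5-(3,4-dimethoxyphenyl)-1-(4-methoxyphenyl)-2-methylidenepent-4-en-1-yl]oxy}dimethylsilane
Product: 13 (S,E)-2-[(S)-(tert-butyldimethylsilyloxy)(4-methoxyphenyl)methyl]-5-(3,4-dimethoxyphenyl)pent-4-en-1-ol, via B-alkyl-9-borabicyclononane 12 (not isolated)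
Conditions: 9-BBN-H (0.5 M in THF, 2 equiv), THF, 0 °C → rt; then NaBO3·4H2O, H2O, rt
Reagents that add atoms: sodium perborate (used as NaBO3·4H2O), [Na+].[Na+].O[B-]1(O)OO[B-](O)(O)OO1
Why: Hydroboration–oxidation with 1,2-asymmetric induction: the B–H bond of 9-BBN-H adds syn across C2=C3 through a four-centre transition state, boron on the unsubstituted C3 and hydrogen on C2, and perborate then replaces boron by oxygen to give C3–OH. The closest known reaction type is the anti-selective hydroboration of 1,1-disubstituted alkenes bearing an allylic silyloxy stereocentre with 9-BBN-H (the rhodium-catalysed variant with catecholborane gives the syn isomer). No ring is closed. The new C2 stereocentre is controlled by C1: in the reactive conformer the C1–H bond lies in the alkene plane, the aryl ring and the silyloxy group sit on opposite faces, and the borane approaches anti to the aryl ring, the larger substituent and the better σ-donor, so that the (S)-ether 11 should give the (1S,2S), 1,2-anti arrangement. Selectivity between the two alkenes is needed and comes from the steric demand of the dialkylborane, which adds to a terminal 1,1-disubstituted alkene far faster than to an internal, aryl-conjugated (E)-alkene; the same demand places boron on C3. Boron on C3 is γ to the silyloxy group, so no β-elimination can follow. The weakly basic perborate oxidation should keep the silyl group on O1, so 13 emerges with C3–OH free and C1–O masked.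

Step 9
Reactants: 14 (E)-but-2-enal
Product: 15 (Z)-2-iodobut-2-enal
Conditions: I2, K2CO3, DMAP (cat.), THF/H2O 1:1, rt
Reagents that add atoms: iodine, II
Why: α-Iodination of an enal by conjugate addition of DMAP, iodination of the resulting enolate and elimination of DMAP; elimination gives the isomer with CHO trans to methyl, which is the (Z)-iodide with iodine cis to methyl.

Step 10
Reactants: 15 (Z)-2-iodobut-2-enal
Product: 16 (Z)-2-iodobut-2-en-1-ol
Conditions: NaBH4, MeOH, 0 °C
Reagents that add atoms: none
Why: 1,2-Reduction of an α-iodo enal by borohydride; the alkene geometry and the C–I bond are not affected.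

Step 11
Reactants: 16 (Z)-2-iodobut-2-en-1-ol
Product: 17 (Z)-tert-butyl[(2-iodobut-2-en-1-yl)oxy]dimethylsilane
Conditions: tBuMe2SiCl, imidazole, CH2Cl2, rt
Reagents that add atoms: tert-butyldimethylsilyl chloride, CC(C)(C)[Si](C)(C)Cl
Why: Standard silylation of a primary allylic alcohol; it masks the hydroxyl for the organolithium step and for the esterification.

Step 12
Reactants: 17 (Z)-tert-butyl[(2-iodobut-2-en-1-yl)oxy]dimethylsilane
Product: 19 (Z)-2-{[(tert-butyldimethylsilyl)oxy]methyl}but-2-enoic acid, via alkenyllithium 18 (not isolated)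
Conditions: tBuLi (2.1 equiv), Et2O, −78 °C; CO2 (dry, excess), −78 °C → rt; aq. NH4Cl, then citric acid to pH 4
Reagents that add atoms: carbon dioxide, O=C=O
Why: Iodine–lithium exchange gives an alkenyllithium that is configurationally stable at −78 °C and is carboxylated with retention, so the carboxyl group takes the place of iodine cis to methyl; the low temperature also suppresses migration of silicon from oxygen to carbon.

Step 13
Reactants: 19 (Z)-2-{[(tert-butyldimethylsilyl)oxy]methyl}but-2-enoic acid; 13 (S,E)-2-[(S)-(tert-butyldimethylsilyloxy)(4-methoxyphenyl)methyl]-5-(3,4-dimethoxyphenyl)pent-4-en-1-ol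
Product: 21 (S,E)-2-[(S)-(tert-butyldimethylsilyloxy)(4-methoxyphenyl)methyl]-5-(3,4-dimethoxyphenyl)pent-4-en-1-yl (Z)-2-[(tert-butyldimethylsilyloxy)methyl]but-2-enoate, via mixed anhydride 20 (not isolated)
Conditions: 2,4,6-Cl3C6H2COCl, Et3N, toluene, rt; then 13, DMAP, toluene, rt
Reagents that add atoms: none
Why: Yamaguchi esterification: DMAP attacks the less hindered enoyl carbonyl of 20 and the acylpyridinium ion is taken by the only free hydroxyl of 13; fast acyl transfer at room temperature leaves little time for Z-to-E isomerisation by reversible conjugate addition.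

Step 14
Reactants: 21 (S,E)-2-[(S)-(tert-butyldimethylsilyloxy)(4-methoxyphenyl)methyl]-5-(3,4-dimethoxyphenyl)pent-4-en-1-yl (Z)-2-[(tert-butyldimethylsilyloxy)methyl]but-2-enoate
Product: 22 (S,E)-5-(3,4-dimethoxyphenyl)-2-[(S)-hydroxy(4-methoxyphenyl)methyl]pent-4-en-1-yl (Z)-2-(hydroxymethyl)but-2-enoate
Conditions: Bu4NF/AcOH (1:1, excess), THF, 0 °C → rt
Reagents that add atoms: none
Why: Fluoride cleavage of both silyl ethers; acetic acid protonates the alkoxides as they form, so neither acyl migration to O1 nor base-induced isomerisation of the enoate should set in, and no acid strong enough to ionise the benzylic carbinol is present.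

## Compound list

1 | (E)-3-(3,4-dimethoxyphenyl)prop-2-enoic acid ((E)-3,4-dimethoxycinnamic acid) | OC(=O)/C=C/c1ccc(OC)c(OC)c1 | starting material
2 | ethoxycarbonyl (E)-3-(3,4-dimethoxyphenyl)prop-2-enoate (mixed carbonic anhydride) | CCOC(=O)OC(=O)/C=C/c1ccc(OC)c(OC)c1 | intermediate
3 | (E)-3-(3,4-dimethoxyphenyl)prop-2-en-1-ol | OC/C=C/c1ccc(OC)c(OC)c1 | intermediate
4 | (E)-4-(3-bromoprop-1-en-1-yl)-1,2-dimethoxybenzene | BrC/C=C/c1ccc(OC)c(OC)c1 | intermediate
5 | 1-(4-methoxyphenyl)ethan-1-one (4-methoxyacetophenone) | CC(=O)c1ccc(OC)cc1 | starting material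
6 | lithium 1-(4-methoxyphenyl)ethen-1-olate | [Li+].[O-]C(=C)c1ccc(OC)cc1 | intermediate
7 | (E)-5-(3,4-dimethoxyphenyl)-1-(4-methoxyphenyl)pent-4-en-1-one | O=C(CC/C=C/c1ccc(OC)c(OC)c1)c1ccc(OC)cc1 | intermediate
8 | (E)-5-(3,4-dimethoxyphenyl)-1-(4-methoxyphenyl)-2-methylidenepent-4-en-1-one | C=C(C/C=C/c1ccc(OC)c(OC)c1)C(=O)c1ccc(OC)cc1 | intermediate
9 | rac-(E)-5-(3,4-dimethoxyphenyl)-1-(4-methoxyphenyl)-2-methylidenepent-4-en-1-ol (racemic at C1) | C=C(C/C=C/c1ccc(OC)c(OC)c1)C(O)c1ccc(OC)cc1 | intermediate
10 | (S,E)-5-(3,4-dimethoxyphenyl)-1-(4-methoxyphenyl)-2-methylidenepent-4-en-1-ol | C=C(C/C=C/c1ccc(OC)c(OC)c1)[C@H](O)c1ccc(OC)cc1 | intermediate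
11 | tert-butyl{[(S,E)-5-(3,4-dimethoxyphenyl)-1-(4-methoxyphenyl)-2-methylidenepent-4-en-1-yl]oxy}dimethylsilane | C=C(C/C=C/c1ccc(OC)c(OC)c1)[C@H](O[Si](C)(C)C(C)(C)C)c1ccc(OC)cc1 | intermediate
12 | 9-[(R,E)-2-[(S)-(tert-butyldimethylsilyloxy)(4-methoxyphenyl)methyl]-5-(3,4-dimethoxyphenyl)pent-4-en-1-yl]-9-borabicyclo[3.3.1]nonane (same spatial arrangement at C2 as in 13; the descriptor changes because boron ranks below carbon) | C(B1C2CCCC1CCC2)[C@H](C/C=C/c1ccc(OC)c(OC)c1)[C@H](O[Si](C)(C)C(C)(C)C)c1ccc(OC)cc1 | intermediate
13 | (S,E)-2-[(S)-(tert-butyldimethylsilyloxy)(4-methoxyphenyl)methyl]-5-(3,4-dimethoxyphenyl)pent-4-en-1-ol | OC[C@H](C/C=C/c1ccc(OC)c(OC)c1)[C@H](O[Si](C)(C)C(C)(C)C)c1ccc(OC)cc1 | intermediate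
14 | (E)-but-2-enal (crotonaldehyde) | C/C=C/C=O | starting material
15 | (Z)-2-iodobut-2-enal | C/C=C(\I)C=O | intermediate
16 | (Z)-2-iodobut-2-en-1-ol | C/C=C(\I)CO | intermediate
17 | (Z)-tert-butyl[(2-iodobut-2-en-1-yl)oxy]dimethylsilane | C/C=C(\I)CO[Si](C)(C)C(C)(C)C | intermediate
18 | [(E)-1-(tert-butyldimethylsilyloxy)but-2-en-2-yl]lithium (lithium cis to methyl) | C/C=C(\[Li])CO[Si](C)(C)C(C)(C)C | intermediate
19 | (Z)-2-{[(tert-butyldimethylsilyl)oxy]methyl}but-2-enoic acid | C/C=C(/CO[Si](C)(C)C(C)(C)C)C(=O)O | intermediate
20 | (Z)-2-{[(tert-butyldimethylsilyl)oxy]methyl}but-2-enoic 2,4,6-trichlorobenzoic anhydride | C/C=C(/CO[Si](C)(C)C(C)(C)C)C(=O)OC(=O)c1c(Cl)cc(Cl)cc1Cl | intermediate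
21 | (S,E)-2-[(S)-(tert-butyldimethylsilyloxy)(4-methoxyphenyl)methyl]-5-(3,4-dimethoxyphenyl)pent-4-en-1-yl (Z)-2-[(tert-butyldimethylsilyloxy)methyl]but-2-enoate | C/C=C(/CO[Si](C)(C)C(C)(C)C)C(=O)OC[C@H](C/C=C/c1ccc(OC)c(OC)c1)[C@H](O[Si](C)(C)C(C)(C)C)c1ccc(OC)cc1 | intermediate
22 | (S,E)-5-(3,4-dimethoxyphenyl)-2-[(S)-hydroxy(4-methoxyphenyl)methyl]pent-4-en-1-yl (Z)-2-(hydroxymethyl)but-2-enoate | C/C=C(/CO)C(=O)OC[C@H](C/C=C/c1ccc(OC)c(OC)c1)[C@H](O)c1ccc(OC)cc1 | target

## Step count and least certain steps

Total: 14 steps. Longest linear sequence: 10 steps (steps 1 to 8, 13 and 14); the acid fragment takes steps 9 to 12.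

Step 8 (key step). The facial selectivity may be poor. The known anti preference was established with alkyl groups on the carbinol carbon, and a flat aryl ring may not dominate the conformer population in the same way. A slow addition to the hindered methylidene would also let hydroboration of the C5=C6 alkene compete, and the silyl group could migrate from O1 to O3 during oxidation. The fallback gives up the hydroboration and sets C2 by alkylation anti to an existing C1 alkoxide. It sets out from bromide 4 and returns at 13. Commercial ethyl 3-(4-methoxyphenyl)-3-oxopropanoate is reduced by Noyori transfer hydrogenation (RuCl[(S,S)-TsDPEN](p-cymene), HCO2H/Et3N) to ethyl (S)-3-hydroxy-3-(4-methoxyphenyl)propanoate F1. Its dianion (LiN(iPr)2, 2.2 equiv, THF, −78 → −20 °C) is alkylated by 4 in a Fráter–Seebach alkylation, which should give ethyl (2R,3S)-2-[(E)-3-(3,4-dimethoxyphenyl)prop-2-en-1-yl]-3-hydroxy-3-(4-methoxyphenyl)propanoate F2. Silylation (tBuMe2SiCl, imidazole, DMF) gives ethyl (2R,3S)-3-[(tert-butyldimethylsilyl)oxy]-2-[(E)-3-(3,4-dimethoxyphenyl)prop-2-en-1-yl]-3-(4-methoxyphenyl)propanoate F3, and iBu2AlH (CH2Cl2, −78 → 0 °C) reduces the ester to 13.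

Step 6. The resolution may lose selectivity if the benzylic, allylic alcohol ionises on the Lewis-acidic titanium centre or if the aryl group weakens the rate difference between the enantiomers. At best half of 9 is kept. The fallback replaces resolution by enantioselective reduction; it sets out from enone 8 and returns at 10. A Corey–Bakshi–Shibata reduction with (R)-2-methyl-CBS-oxazaborolidine and catecholborane in toluene at −78 °C should give 10 if the aryl ring acts as the larger group, as it does in aryl alkyl ketones. No new compound is made.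

Step 13. The Z-enoate may isomerise to the E isomer through reversible conjugate addition of DMAP or chloride to the activated acyl species, especially if acyl transfer is slowed by the bulky silyl ether next to C3–OH. The fallback forms the ester by carbonylation instead of acyl transfer; it sets out from 13 and iodide 17 and returns at 21. Under carbon monoxide (1 atm) with Pd(PPh3)4 (zerovalent palladium) and Et3N in DMF at 60 °C, oxidative addition of 17, insertion of carbon monoxide and alcoholysis of the acylpalladium species by 13 should give 21 with the geometry of 17 retained. No new compound is made.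

Step 14. Cleavage of the hindered benzylic silyl ether under buffered fluoride may be slow. Forcing it invites acyl migration to O1 under basic conditions or ionisation at C1 under acidic ones. The fallback removes that silyl group before the ester exists and relies on primary-over-secondary selection in the acylation; it sets out from 13 and returns at 22. Bu4NF in THF converts 13 into (1S,2S)-2-[(E)-3-(3,4-dimethoxyphenyl)prop-2-en-1-yl]-1-(4-methoxyphenyl)propane-1,3-diol F4. Mixed anhydride 20 with DMAP at −20 °C should acylate the primary hydroxyl to give (2S,3S)-2-[(E)-3-(3,4-dimethoxyphenyl)prop-2-en-1-yl]-3-hydroxy-3-(4-methoxyphenyl)propyl (Z)-2-[(tert-butyldimethylsilyloxy)methyl]but-2-enoate F5. HF·pyridine in THF/pyridine at 0 °C then removes the remaining primary allylic silyl ether to give 22.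

Step 3. Proton transfer between product 7 and enolate 6 can lead to dialkylation, and the electron-rich bromide 4 can be lost by ionisation before it is alkylated. The fallback avoids both the bromide and the ketone enolate; it sets out from alcohol 3 and returns at 7. Methyl chloroformate and pyridine give (E)-3-(3,4-dimethoxyphenyl)prop-2-en-1-yl methyl carbonate F6. A Tsuji–Trost allylation of commercial ethyl 3-(4-methoxyphenyl)-3-oxopropanoate with Pd(PPh3)4 (zerovalent palladium) in THF should give the linear product ethyl (E)-5-(3,4-dimethoxyphenyl)-2-(4-methoxybenzoyl)pent-4-enoate F7 (racemic). Saponification (NaOH, EtOH/H2O), acidification and warming then decarboxylate it to 7.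

## Further compounds

F1 | step 8 | ethyl (S)-3-hydroxy-3-(4-methoxyphenyl)propanoate | CCOC(=O)C[C@H](O)c1ccc(OC)cc1
F2 | step 8 | ethyl (2R,3S)-2-[(E)-3-(3,4-dimethoxyphenyl)prop-2-en-1-yl]-3-hydroxy-3-(4-methoxyphenyl)propanoate | CCOC(=O)[C@H](C/C=C/c1ccc(OC)c(OC)c1)[C@H](O)c1ccc(OC)cc1
F3 | step 8 | ethyl (2R,3S)-3-[(tert-butyldimethylsilyl)oxy]-2-[(E)-3-(3,4-dimethoxyphenyl)prop-2-en-1-yl]-3-(4-methoxyphenyl)propanoate | CCOC(=O)[C@H](C/C=C/c1ccc(OC)c(OC)c1)[C@H](O[Si](C)(C)C(C)(C)C)c1ccc(OC)cc1
F0 | step 6 | none | none
F0 | step 13 | none | none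
F4 | step 14 | (1S,2S)-2-[(E)-3-(3,4-dimethoxyphenyl)prop-2-en-1-yl]-1-(4-methoxyphenyl)propane-1,3-diol | OC[C@H](C/C=C/c1ccc(OC)c(OC)c1)[C@H](O)c1ccc(OC)cc1
F5 | step 14 | (2S,3S)-2-[(E)-3-(3,4-dimethoxyphenyl)prop-2-en-1-yl]-3-hydroxy-3-(4-methoxyphenyl)propyl (Z)-2-[(tert-butyldimethylsilyloxy)methyl]but-2-enoate | C/C=C(/CO[Si](C)(C)C(C)(C)C)C(=O)OC[C@H](C/C=C/c1ccc(OC)c(OC)c1)[C@H](O)c1ccc(OC)cc1
F6 | step 3 | (E)-3-(3,4-dimethoxyphenyl)prop-2-en-1-yl methyl carbonate | COC(=O)OC/C=C/c1ccc(OC)c(OC)c1
F7 | step 3 | ethyl (E)-5-(3,4-dimethoxyphenyl)-2-(4-methoxybenzoyl)pent-4-enoate (racemic) | CCOC(=O)C(C/C=C/c1ccc(OC)c(OC)c1)C(=O)c1ccc(OC)cc1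
A1 | alternative 1 | (R)-1-(3,4-dimethoxyphenyl)prop-2-en-1-yl (S)-3-hydroxy-3-(4-methoxyphenyl)propanoate | C=C[C@@H](OC(=O)C[C@H](O)c1ccc(OC)cc1)c1ccc(OC)c(OC)c1
A2 | alternative 1 | (2R,3S)-2-[(E)-3-(3,4-dimethoxyphenyl)prop-2-en-1-yl]-3-hydroxy-3-(4-methoxyphenyl)propanoic acid | OC(=O)[C@H](C/C=C/c1ccc(OC)c(OC)c1)[C@H](O)c1ccc(OC)cc1
A3 | alternative 2 | (S,E)-5-(3,4-dimethoxyphenyl)-2-[(methoxymethoxy)methyl]pent-4-enal | COCOC[C@H](C/C=C/c1ccc(OC)c(OC)c1)C=O
A4 | alternative 2 | (1S,2S,E)-5-(3,4-dimethoxyphenyl)-2-[(methoxymethoxy)methyl]-1-(4-methoxyphenyl)pent-4-en-1-ol | COCOC[C@H](C/C=C/c1ccc(OC)c(OC)c1)[C@H](O)c1ccc(OC)cc1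
A5 | alternative 3 | (1S,2S)-2-[(E)-3-(3,4-dimethoxyphenyl)prop-2-en-1-yl]-1-(4-methoxyphenyl)propane-1,3-diol | OC[C@H](C/C=C/c1ccc(OC)c(OC)c1)[C@H](O)c1ccc(OC)cc1
A6 | alternative 3 | (2S,3S)-2-[(E)-3-(3,4-dimethoxyphenyl)prop-2-en-1-yl]-3-hydroxy-3-(4-methoxyphenyl)propyl (Z)-2-[(tert-butyldimethylsilyloxy)methyl]but-2-enoate | C/C=C(/CO[Si](C)(C)C(C)(C)C)C(=O)OC[C@H](C/C=C/c1ccc(OC)c(OC)c1)[C@H](O)c1ccc(OC)cc1
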